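## Analysis of the target

trans-Diptoindonesin B (24) is a resveratrol trimer in which two 2-aryl-2,3-dihydrobenzofurans are joined by one sp3–sp2 bond. DHB-1 (O1, C2, C3, C3a to C7a) carries a 4-hydroxyphenyl group on C2, an (E)-3,5-dihydroxystyryl group on C5 and, on C3, carbon C4' of DHB-2 (O1', C2', C3', C3a' to C7a'). DHB-2 carries a 4-hydroxyphenyl group on C2', a 3,5-dihydroxyphenyl group on C3' and a hydroxyl on C6'. The four stereocentres C2, C3, C2' and C3' are all S; each ring is 2,3-trans, but the two trans pairs are insulated from each other by the rotating C3–C4' bond, so each pair needs its own source of absolute configuration. Sensitive elements are the seven phenols (oxidation), the electron-rich stilbene (electrophiles, oxidants), the benzylic C2–O1 and C2'–O1' bonds (acid ionisation, since each carbon bears a para-oxygenated aryl group) and the multiply benzylic C3–H and C3'–H bonds. The hard part is the C3–C4' bond: C4' is meta to both oxygens of its ring and ortho to the substituted C3a', so electrophilic substitution cannot reach it, and C3 is a hindered secondary benzylic carbon next to a stereocentre. The plan rests on the substitution of C3 in DHB-1: it is bonded to the fused arene carbon C3a, to C2 and to exactly one further carbon, trans to the C2 aryl group. That is the pattern left when the fused aryl carbon of a 2-arylchroman-4-one shifts from the carbonyl carbon to the neighbouring CH2 and pushes the carbonyl carbon out of the ring as a carboxyl group, which then serves as the handle for the C3–C4' bond.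

## Retrosynthetic reasoning

**O–CH3 bonds.** The seven phenols of 24 are traced back to the heptamethyl ether 23. Methyl ethers are the only phenol protection that tolerates every reagent class used earlier (strong acid with an iodine oxidant, an organomagnesium reagent, a metal carbene, low-valent nickel). The forward step has to remove seven methyl groups with a boron Lewis acid without irreversibly opening either benzylic C–O bond.

**C3–C4' bond.** 23 is cut between the two ring systems into redox-active ester 10 and aryl iodide 22. This is the only cut that separates the two stereochemical pairs, so each half can be made and checked alone. Because C4' cannot be reached by electrophilic substitution, it carries a halogen, and C3 carries the carboxyl group that the key step delivers. The forward reaction is a nickel-catalysed decarboxylative arylation. C3 becomes a planar radical, so the configuration it had before is irrelevant; what must survive up to this point is C2, which then directs the incoming arene to the trans face.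

**C5–vinyl bond and carboxyl activation.** 10 comes from acid 9 and this from methyl ester 8, which is cut at the aryl–vinyl bond into bromide 6 and styrene 7 (Heck reaction). The stilbene is installed after the oxidative rearrangement, because an electron-rich stilbene would not survive an electrophilic iodine oxidant. It is installed before the nickel step, because an aryl bromide would compete there with iodide 22.

**C3–C3a bond (key disconnection).** Ester 6 is traced back to flavanone 3 by reversing a 1,2-shift: the C3–C3a bond is cut and C3a is reattached to the ester carbon, which becomes the ring carbonyl. This is done here because it turns a dihydrobenzofuran with two stereocentres and a quaternary-type substitution problem into a chromanone with one stereocentre. The forward step has to move the fused aryl carbon and not the C2 aryl group, and must keep C2 configured.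

**C2–aryl bond.** 3 is cut into chromone 1 and boronic acid 2. A catalytic asymmetric conjugate addition sets C2, the stereocentre from which C3 is derived twice (in the rearrangement and again in the coupling).

**C4'–halogen and C2' configuration.** Iodide 22 comes from bromide 21 by halogen exchange, and 21 from its cis isomer 20 by epimerisation at C2'. The acid-labile C2'–O1' bond, a liability elsewhere, is used here to reach the more stable trans ring while C3' stays fixed.

**C2'–C3' bond.** 20 is cut between its two stereocentres to diazo compound 19, made from hydrazone 18; an enantioselective intramolecular carbene C–H insertion forms the ring. 18 comes from ketone 17, this from carbinol 16, and 16 from aldehyde 14 and Grignard reagent 15 (C3'–aryl bond). 14 is the ether of phenol 12 with benzyl chloride 13 (O1'–C2' atoms), and 12 comes from aldehyde 11 by selective cleavage of the methoxy group next to the carbonyl. 11 is chosen because it already has the 1,2,3,5-pattern of the central ring: a carbon flanked by bromine and oxygen, with a methoxy group para to it.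

## Alternatives that were turned down

**Alternative 1:** The central benzene ring is disconnected at C3a'–C4' and built last onto the preformed oxygen ring of DHB-2. In the forward step a base forms an extended dienolate of an alkylidene oxygen heterocycle; the ring CH2 (future C3a') adds to a side-chain ketone (future C4'), and dehydration and tautomerisation give the phenol A1, which carries a ketal-masked 5-bromo-2-(4-methoxybenzyloxy)benzoyl group on C4'.
- For: the C4' substituent is placed by ring synthesis, so no halogen has to be brought to a position that is meta to both oxygens and no hindered cross-coupling is needed; the C6' hydroxyl emerges free and differentiated. On this point it is stronger than the chosen route, whose DHB-2 arm needs eight steps to place a halogen at C4'.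
- Against: C4' ends up bonded to a carbonyl carbon, so DHB-1 still has to be built on that ketone. C2 and C3 would then be set under the influence of stereocentres four bonds away across a rotating aryl–carbon bond, which gives no reliable control. The sequence is linear, and the strongly basic aldolisation acts next to C3'.
- Comparison: the chosen strategy gives up the elegant arene construction and offers instead catalyst control of C2, a stereospecific origin of C3, and full convergence of two separately secured halves.

**Alternative 2:** The bonds C3–C4' and C3a'–C3' are cut together. In the forward step fluoride releases aryne A4 (3,5-dimethoxybenzyne); the enolate carbon of β-keto lactone A3 adds to it and the resulting aryl anion takes over the aroyl group, giving A2 by acyl-alkylation.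
- For: two carbon–carbon bonds at the congested central ring form in one metal-free operation, with regiochemistry dictated by the methoxy group next to the aryne. In step economy for the carbon skeleton this is clearly stronger than the chosen route.
- Against: A2 has no fixed stereocentre (C3 is enolisable). All four stereocentres, two ring closures (lactone carbon to C2 with its aryl group, ketone carbon to C3' with C2' and its aryl group) and all relative control between the halves remain to be solved afterwards, by diastereoselection with nothing to relay it. The acidic lactone is also exposed to fluoride and to the aryl anion.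
- Comparison: the chosen strategy is slower in building the skeleton but sets absolute configuration first and never has to correlate the two halves.

**Alternative 3:** DHB-1 is disconnected at O1–C7a. In the forward step the C2 alkoxide displaces fluoride from a 2-fluoro-5-formylphenyl group on C3 (SNAr activated by the para formyl group), giving aldehyde A5, whose formyl group is then olefinated to the stilbene.
- For: the ring closure touches neither C2 nor C3, and the formyl group serves twice, as activator and as handle for an E-selective olefination. This endgame is gentler than the chosen one, because no stilbene is exposed to palladium or to a radical coupling.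
- Against: the difficulty is only moved. The open-chain alcohol must already have C2 and C3 correctly configured, with C3 bearing both the fluoroarene and the hindered C4' arene, and there is no dependable asymmetric construction of that triaryl-substituted carbon pair. A DHB-2 block with a C4' handle is needed just the same.
- Comparison: the chosen strategy answers exactly that open question. C3 is functionalised and configured in one rearrangement from a flavanone that is one catalytic step from commercial material.

Key step: step 2

## Assumptions

- 2-Bromo-4,6-dimethoxybenzaldehyde (11) is taken as a catalogue compound.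
- The sense of induction of the chiral diene in step 1 is assigned by analogy with related substrates; if the first run shows the opposite sense, the antipodal ligand is used. In step 11 the enantiomer of the dirhodium carboxylate that gives 20 is chosen by trial.

## Route

Step 1
Reactants: 1 6-bromochromone; 2 4-methoxyphenylboronic acid
Product: 3 (2S)-6-bromo-2-(4-methoxyphenyl)chroman-4-one
Conditions: [RhCl(C2H4)2]2 (2.5 mol %), (S,S)-Ph-bod* [(1S,4S)-2,5-diphenylbicyclo[2.2.2]octa-2,5-diene] (5.5 mol %), aq K3PO4 (0.5 equiv), toluene/H2O, 30 °C
Reagents that add atoms: none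
Why: Rhodium-catalysed asymmetric 1,4-addition of an arylboronic acid to a chromone (Hayashi–Miyaura type); the aryl–rhodium species held by the chiral diene adds to one face of the C2=C3 bond and sets C2, and the aryl bromide is inert to monovalent rhodium. Weak base and short contact time keep the flavanone from opening to the chalcone, which would racemise C2.

Step 2
Reactants: 3 (2S)-6-bromo-2-(4-methoxyphenyl)chroman-4-one
Product: 6 methyl (2S,3S)-5-bromo-2-(4-methoxyphenyl)-2,3-dihydrobenzofuran-3-carboxylate, via enol ether 4 (not isolated), via ketal iodane 5 (not isolated)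
Conditions: PhI(OAc)2 (1.2 equiv), conc. H2SO4 (0.3 equiv), HC(OMe)3, 0 °C → rt
Reagents that add atoms: trimethyl orthoformate, COC(OC)OC
Why: Acid and the orthoester convert ketone 3 into enol ether 4, which the electrophilic trivalent iodine reagent attacks at C3 on the face opposite the C2 aryl group while methanol adds to C4, giving ketal iodane 5 with an equatorial C3–I bond. That bond is antiperiplanar to the C4–C4a ring bond, so the fused aryl carbon shifts from C4 to C3 through a bridged phenonium-type transition state as iodobenzene leaves, and C4 is expelled from the ring as a dimethoxycarbenium ion that collapses to the methyl ester. The closest known reaction type is the oxidative ring contraction of flavanones and other chroman-4-ones with PhI(OAc)2 or Tl(NO3)3 in trimethyl orthoformate, a cyclic case of the oxidative 1,2-aryl shift of aryl ketones to arylacetic esters. The five-membered ring is not closed from an open chain but arises by contraction of the six-membered ring: the C3–C3a bond forms by a 3-exo-type attack of the ipso carbon on C3 while the old C4–C4a bond breaks in the same event. The new stereocentre C3 is controlled by C2: iodination anti to the aryl group followed by inversion at C3 places the ester trans, and trans is also the thermodynamic epimer of this enolisable ester, so kinetic and equilibrium control both give (2S,3S). The step needs migration of the fused ring and not of the C2 anisyl group, and it needs C2 to stay configured; the first is secured by the two ketal oxygens that stabilise the departing carbon, by the ring oxygen ortho to the migrating carbon and by the equatorial geometry that keeps the anisyl group gauche to the leaving group, the second by fast conversion of the ketone into 4, which closes the retro-oxa-Michael channel. The bromine is meta to the migrating carbon and only a spectator; it stands in for the styryl group, which would not survive the oxidant.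

Step 3
Reactants: 6 methyl (2S,3S)-5-bromo-2-(4-methoxyphenyl)-2,3-dihydrobenzofuran-3-carboxylate; 7 3,5-dimethoxystyrene
Product: 8 methyl (2S,3S)-5-[(E)-2-(3,5-dimethoxyphenyl)ethenyl]-2-(4-methoxyphenyl)-2,3-dihydrobenzofuran-3-carboxylate
Conditions: Pd(OAc)2 (5 mol %), P(o-tol)3 (10 mol %), Cy2NMe, DMF, 90 °C
Reagents that add atoms: none
Why: Mizoroki–Heck coupling of an aryl bromide with a styrene; syn insertion and syn β-hydride elimination give the E-stilbene. The hindered tertiary amine is too weak to remove the C3 ester proton, so neither stereocentre is at risk.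

Step 4
Reactants: 8 methyl (2S,3S)-5-[(E)-2-(3,5-dimethoxyphenyl)ethenyl]-2-(4-methoxyphenyl)-2,3-dihydrobenzofuran-3-carboxylate
Product: 9 (2S,3S)-5-[(E)-2-(3,5-dimethoxyphenyl)ethenyl]-2-(4-methoxyphenyl)-2,3-dihydrobenzofuran-3-carboxylic acid
Conditions: Me3SnOH (4 equiv), ClCH2CH2Cl, 70 °C; then cold 0.5 M HCl
Reagents that add atoms: trimethyltin hydroxide, C[Sn](C)(C)O
Why: Methyl ester cleavage with Me3SnOH proceeds by neutral acyl transfer at tin without a free ester enolate, so E1cB opening of the O1–C2 bond, which would racemise C2, is avoided. The stilbene and the aryl ethers are untouched.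

Step 5
Reactants: 9 (2S,3S)-5-[(E)-2-(3,5-dimethoxyphenyl)ethenyl]-2-(4-methoxyphenyl)-2,3-dihydrobenzofuran-3-carboxylic acid
Product: 10 1,3-dioxoisoindolin-2-yl (2S,3S)-5-[(E)-2-(3,5-dimethoxyphenyl)ethenyl]-2-(4-methoxyphenyl)-2,3-dihydrobenzofuran-3-carboxylate
Conditions: N-hydroxyphthalimide (1.1 equiv), DIC (1.1 equiv), DMAP (5 mol %), CH2Cl2, 0 °C → rt
Reagents that add atoms: N-hydroxyphthalimide, O=C1c2ccccc2C(=O)N1O
Why: Carbodiimide (Steglich-type) esterification to the redox-active N-acyloxyphthalimide; the amine is kept catalytic so that the more acidic C3–H of the active ester is not removed.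

Step 6
Reactants: 11 2-bromo-4,6-dimethoxybenzaldehyde
Product: 12 2-bromo-6-hydroxy-4-methoxybenzaldehyde
Conditions: BCl3 (1.2 equiv), CH2Cl2, −78 → 0 °C; then H2O
Reagents that add atoms: none
Why: Chelation-controlled demethylation: boron binds the carbonyl oxygen and the neighbouring methoxy oxygen, so only the ether ortho to the aldehyde is cleaved and the para methoxy group (future C6'–OMe) stays.

Step 7
Reactants: 12 2-bromo-6-hydroxy-4-methoxybenzaldehyde; 13 4-methoxybenzyl chloride
Product: 14 2-bromo-4-methoxy-6-[(4-methoxyphenyl)methoxy]benzaldehyde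
Conditions: K2CO3, KI (cat.), DMF, 60 °C
Reagents that add atoms: none
Why: Williamson etherification of the phenol; the benzylic CH2 introduced here is the future C2' with its aryl group.

Step 8
Reactants: 14 2-bromo-4-methoxy-6-[(4-methoxyphenyl)methoxy]benzaldehyde; 15 3,5-dimethoxyphenylmagnesium chloride
Product: 16 {2-bromo-4-methoxy-6-[(4-methoxyphenyl)methoxy]phenyl}(3,5-dimethoxyphenyl)methanol (racemic)
Conditions: THF, −20 → 0 °C; then aq NH4Cl
Reagents that add atoms: none
Why: Grignard addition to the aldehyde forms the C3'–aryl bond; at this temperature addition is far faster than halogen–magnesium exchange at the aryl bromide. The carbinol centre is removed in the next step.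

Step 9
Reactants: 16 {2-bromo-4-methoxy-6-[(4-methoxyphenyl)methoxy]phenyl}(3,5-dimethoxyphenyl)methanol
Product: 17 {2-bromo-4-methoxy-6-[(4-methoxyphenyl)methoxy]phenyl}(3,5-dimethoxyphenyl)methanone
Conditions: Dess–Martin periodinane (1.3 equiv), CH2Cl2, rt
Reagents that add atoms: none
Why: Dess–Martin oxidation of a diaryl carbinol to the benzophenone; the benzyl ether and the aryl bromide are inert.

Step 10
Reactants: 17 {2-bromo-4-methoxy-6-[(4-methoxyphenyl)methoxy]phenyl}(3,5-dimethoxyphenyl)methanone
Product: 18 {2-bromo-4-methoxy-6-[(4-methoxyphenyl)methoxy]phenyl}(3,5-dimethoxyphenyl)methanone hydrazone (E/Z mixture)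
Conditions: N2H4·H2O (20 equiv), AcOH (0.2 equiv), n-BuOH, 120 °C (sealed tube)
Reagents that add atoms: hydrazine, NN
Why: Acid-catalysed condensation of a diaryl ketone with hydrazine; the large excess and high temperature are needed because one aryl ring is substituted at both ortho positions. Both hydrazone isomers give the same diazo compound.

Step 11
Reactants: 18 {2-bromo-4-methoxy-6-[(4-methoxyphenyl)methoxy]phenyl}(3,5-dimethoxyphenyl)methanone hydrazone
Product: 20 (2R,3S)-4-bromo-3-(3,5-dimethoxyphenyl)-6-methoxy-2-(4-methoxyphenyl)-2,3-dihydrobenzofuran, via diazo compound 19 (not isolated)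
Conditions: MnO2 (8 equiv), CH2Cl2, 0 °C, filter; then Rh2(PTAD)4 (dirhodium tetrakis[N-phthaloyl-(1-adamantyl)glycinate], 1 mol %, its enantiomer chosen for the 2R,3S product), CH2Cl2, −20 °C → rt
Reagents that add atoms: none
Why: Oxidation of the hydrazone to the diaryldiazomethane and enantioselective intramolecular 1,5 C–H insertion of the resulting donor/donor rhodium carbene into the benzylic ether C–H bond, the known entry to 2,3-diaryl-2,3-dihydrobenzofurans. The concerted insertion gives the cis ring; the chiral carboxylate ligands select the carbene face and so set C3' (S), the centre that is kept. The two ortho substituents disfavour the usual side reaction, azine formation.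

Step 12
Reactants: 20 (2R,3S)-4-bromo-3-(3,5-dimethoxyphenyl)-6-methoxy-2-(4-methoxyphenyl)-2,3-dihydrobenzofuran
Product: 21 (2S,3S)-4-bromo-3-(3,5-dimethoxyphenyl)-6-methoxy-2-(4-methoxyphenyl)-2,3-dihydrobenzofuran
Conditions: BF3·OEt2 (1.0 equiv), CH2Cl2, −40 → 0 °C
Reagents that add atoms: none
Why: Acid-mediated epimerisation of a 2-(4-methoxyphenyl)-2,3-dihydrobenzofuran: the Lewis acid ionises the C2'–O1' bond to a para-methoxybenzylic cation, which recloses on the phenol oxygen to the more stable trans ring. C3' is not touched, so C2' goes from R to S under its control; low temperature and short contact time let the cation close before it can lose the C3' proton.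

Step 13
Reactants: 21 (2S,3S)-4-bromo-3-(3,5-dimethoxyphenyl)-6-methoxy-2-(4-methoxyphenyl)-2,3-dihydrobenzofuran
Product: 22 (2S,3S)-3-(3,5-dimethoxyphenyl)-4-iodo-6-methoxy-2-(4-methoxyphenyl)-2,3-dihydrobenzofuran
Conditions: CuI (10 mol %), trans-N,N'-dimethylcyclohexane-1,2-diamine (20 mol %), NaI (3 equiv), 1,4-dioxane, 110 °C
Reagents that add atoms: sodium iodide, [Na+].[I-]
Why: Copper-catalysed aromatic Finkelstein reaction, driven by precipitation of NaBr in dioxane; the neutral conditions leave both stereocentres alone and give the more reactive partner for nickel.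

Step 14
Reactants: 10 1,3-dioxoisoindolin-2-yl (2S,3S)-5-[(E)-2-(3,5-dimethoxyphenyl)ethenyl]-2-(4-methoxyphenyl)-2,3-dihydrobenzofuran-3-carboxylate; 22 (2S,3S)-3-(3,5-dimethoxyphenyl)-4-iodo-6-methoxy-2-(4-methoxyphenyl)-2,3-dihydrobenzofuran
Product: 23 (2S,3S)-3-(3,5-dimethoxyphenyl)-4-[(2S,3S)-5-[(E)-2-(3,5-dimethoxyphenyl)ethenyl]-2-(4-methoxyphenyl)-2,3-dihydrobenzofuran-3-yl]-6-methoxy-2-(4-methoxyphenyl)-2,3-dihydrobenzofuran
Conditions: NiCl2·glyme (20 mol %), 4,4'-di-tert-butyl-2,2'-bipyridine (22 mol %), Zn dust (3 equiv), DMA, rt
Reagents that add atoms: none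
Why: Nickel-catalysed decarboxylative cross-electrophile coupling of an N-acyloxyphthalimide with an aryl iodide: zerovalent nickel inserts into the C–I bond of 22, single-electron reduction of 10 releases CO2 and the benzylic C3 radical, and capture by the aryl–nickel species followed by reductive elimination forms C3–C4'. C3 is planar at the radical stage and the new bond forms on the face opposite the C2 anisyl group, so C3 is set S (trans) under control of C2; C2, C2' and C3' take no part.

Step 15
Reactants: 23 (2S,3S)-3-(3,5-dimethoxyphenyl)-4-[(2S,3S)-5-[(E)-2-(3,5-dimethoxyphenyl)ethenyl]-2-(4-methoxyphenyl)-2,3-dihydrobenzofuran-3-yl]-6-methoxy-2-(4-methoxyphenyl)-2,3-dihydrobenzofuran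
Product: 24 trans-diptoindonesin B, 5-[(2S,3S)-4-[(2S,3S)-5-[(E)-2-(3,5-dihydroxyphenyl)ethenyl]-2-(4-hydroxyphenyl)-2,3-dihydrobenzofuran-3-yl]-6-hydroxy-2-(4-hydroxyphenyl)-2,3-dihydrobenzofuran-3-yl]benzene-1,3-diol
Conditions: BBr3 (20 equiv), CH2Cl2, −78 °C → rt; then MeOH, H2O, under argon
Reagents that add atoms: none
Why: Lewis-acid cleavage of aryl methyl ethers with BBr3, the usual last step for permethylated stilbenoids; the E-alkene is inert, and a dihydrobenzofuran that opens reversibly at its benzylic C–O bond recloses to the same trans ring because the neighbouring stereocentre is untouched. Work-up under argon limits oxidation of the heptaphenol.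

## Compound list

1 | 6-bromochromone (6-bromo-4H-chromen-4-one) | O=c1ccoc2ccc(Br)cc12 | starting material
2 | 4-methoxyphenylboronic acid | COc1ccc(B(O)O)cc1 | starting material
3 | (2S)-6-bromo-2-(4-methoxyphenyl)chroman-4-one | COc1ccc([C@H]2Oc3ccc(Br)cc3C(=O)C2)cc1 | intermediate
4 | (2S)-6-bromo-4-methoxy-2-(4-methoxyphenyl)-2H-chromene | COc1ccc([C@H]2Oc3ccc(Br)cc3C(OC)=C2)cc1 | intermediate (not isolated)
5 | [(2R,3R)-6-bromo-4,4-dimethoxy-2-(4-methoxyphenyl)chroman-3-yl](phenyl)-λ3-iodanyl acetate | COc1ccc([C@H]2Oc3ccc(Br)cc3C(OC)(OC)[C@@H]2I(OC(C)=O)c2ccccc2)cc1 | intermediate (not isolated)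
6 | methyl (2S,3S)-5-bromo-2-(4-methoxyphenyl)-2,3-dihydrobenzofuran-3-carboxylate | COc1ccc([C@H]2Oc3ccc(Br)cc3[C@@H]2C(=O)OC)cc1 | intermediate
7 | 3,5-dimethoxystyrene | C=Cc1cc(OC)cc(OC)c1 | starting material
8 | methyl (2S,3S)-5-[(E)-2-(3,5-dimethoxyphenyl)ethenyl]-2-(4-methoxyphenyl)-2,3-dihydrobenzofuran-3-carboxylate | COc1ccc([C@H]2Oc3ccc(/C=C/c4cc(OC)cc(OC)c4)cc3[C@@H]2C(=O)OC)cc1 | intermediate
9 | (2S,3S)-5-[(E)-2-(3,5-dimethoxyphenyl)ethenyl]-2-(4-methoxyphenyl)-2,3-dihydrobenzofuran-3-carboxylic acid | COc1ccc([C@H]2Oc3ccc(/C=C/c4cc(OC)cc(OC)c4)cc3[C@@H]2C(=O)O)cc1 | intermediate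
10 | 1,3-dioxoisoindolin-2-yl (2S,3S)-5-[(E)-2-(3,5-dimethoxyphenyl)ethenyl]-2-(4-methoxyphenyl)-2,3-dihydrobenzofuran-3-carboxylate | COc1ccc([C@H]2Oc3ccc(/C=C/c4cc(OC)cc(OC)c4)cc3[C@@H]2C(=O)ON2C(=O)c3ccccc3C2=O)cc1 | intermediate
11 | 2-bromo-4,6-dimethoxybenzaldehyde | COc1cc(OC)c(C=O)c(Br)c1 | starting material
12 | 2-bromo-6-hydroxy-4-methoxybenzaldehyde | COc1cc(O)c(C=O)c(Br)c1 | intermediate
13 | 4-methoxybenzyl chloride | COc1ccc(CCl)cc1 | starting material
14 | 2-bromo-4-methoxy-6-[(4-methoxyphenyl)methoxy]benzaldehyde | COc1ccc(COc2cc(OC)cc(Br)c2C=O)cc1 | intermediate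
15 | 3,5-dimethoxyphenylmagnesium chloride | COc1cc(OC)cc([Mg]Cl)c1 | starting material
16 | {2-bromo-4-methoxy-6-[(4-methoxyphenyl)methoxy]phenyl}(3,5-dimethoxyphenyl)methanol (racemic) | COc1ccc(COc2cc(OC)cc(Br)c2C(O)c2cc(OC)cc(OC)c2)cc1 | intermediate
17 | {2-bromo-4-methoxy-6-[(4-methoxyphenyl)methoxy]phenyl}(3,5-dimethoxyphenyl)methanone | COc1ccc(COc2cc(OC)cc(Br)c2C(=O)c2cc(OC)cc(OC)c2)cc1 | intermediate
18 | {2-bromo-4-methoxy-6-[(4-methoxyphenyl)methoxy]phenyl}(3,5-dimethoxyphenyl)methanone hydrazone | COc1ccc(COc2cc(OC)cc(Br)c2C(=NN)c2cc(OC)cc(OC)c2)cc1 | intermediate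
19 | 1-bromo-2-[diazo(3,5-dimethoxyphenyl)methyl]-5-methoxy-3-[(4-methoxyphenyl)methoxy]benzene | COc1ccc(COc2cc(OC)cc(Br)c2C(=[N+]=[N-])c2cc(OC)cc(OC)c2)cc1 | intermediate (not isolated)
20 | (2R,3S)-4-bromo-3-(3,5-dimethoxyphenyl)-6-methoxy-2-(4-methoxyphenyl)-2,3-dihydrobenzofuran (cis) | Brc1cc(OC)cc2c1[C@H](c1cc(OC)cc(OC)c1)[C@H](c1ccc(OC)cc1)O2 | intermediate
21 | (2S,3S)-4-bromo-3-(3,5-dimethoxyphenyl)-6-methoxy-2-(4-methoxyphenyl)-2,3-dihydrobenzofuran (trans) | Brc1cc(OC)cc2c1[C@H](c1cc(OC)cc(OC)c1)[C@@H](c1ccc(OC)cc1)O2 | intermediate
22 | (2S,3S)-3-(3,5-dimethoxyphenyl)-4-iodo-6-methoxy-2-(4-methoxyphenyl)-2,3-dihydrobenzofuran | Ic1cc(OC)cc2c1[C@H](c1cc(OC)cc(OC)c1)[C@@H](c1ccc(OC)cc1)O2 | intermediate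
23 | (2S,3S)-3-(3,5-dimethoxyphenyl)-4-[(2S,3S)-5-[(E)-2-(3,5-dimethoxyphenyl)ethenyl]-2-(4-methoxyphenyl)-2,3-dihydrobenzofuran-3-yl]-6-methoxy-2-(4-methoxyphenyl)-2,3-dihydrobenzofuran | COc1ccc([C@H]2Oc3ccc(/C=C/c4cc(OC)cc(OC)c4)cc3[C@@H]2c2cc(OC)cc3c2[C@H](c2cc(OC)cc(OC)c2)[C@@H](c2ccc(OC)cc2)O3)cc1 | intermediate
24 | trans-diptoindonesin B | Oc1ccc([C@H]2Oc3ccc(/C=C/c4cc(O)cc(O)c4)cc3[C@@H]2c2cc(O)cc3c2[C@H](c2cc(O)cc(O)c2)[C@@H](c2ccc(O)cc2)O3)cc1 | target

## Step count and least certain steps

Total: 15 steps. Longest linear sequence: 10 steps (steps 6 to 13, then 14 and 15); the other branch (steps 1 to 5) joins at step 14.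

**Step 2 (key step).** Most likely failures are a competing 1,2-shift of the electron-rich anisyl group from C2 to C3 and dehydrogenation of the chromanone, both of which consume the iodane without ring contraction, and acid-induced opening of the pyranone before enol ether formation, which would racemise C2. The fallback leaves the rearrangement and builds 6 by carbene C–H insertion. It sets out from 13: methyl 2-(5-bromo-2-hydroxyphenyl)acetate F1 is alkylated with 13 (K2CO3, DMF) to methyl 2-{5-bromo-2-[(4-methoxyphenyl)methoxy]phenyl}acetate F2. Diazo transfer (4-acetamidobenzenesulfonyl azide, DBU, MeCN) gives methyl 2-{5-bromo-2-[(4-methoxyphenyl)methoxy]phenyl}-2-diazoacetate F3. A chiral dirhodium carboxylate such as Rh2(R-PTTL)4 (dirhodium tetrakis[N-phthaloyl-(R)-tert-leucinate]) in toluene at low temperature closes the ring by insertion into the benzylic ether C–H bond, giving the cis ester methyl (2S,3R)-5-bromo-2-(4-methoxyphenyl)-2,3-dihydrobenzofuran-3-carboxylate F4. NaOMe in MeOH then epimerises C3 and the route is rejoined at 6.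

**Step 14.** The hindered benzylic C3 radical may be captured too slowly by the ortho-substituted aryl–nickel species, so that radical dimerisation, hydrogen abstraction, β-scission of the C2–O1 bond or addition to the stilbene take over; facial selectivity at C3 may also be incomplete. The fallback replaces the cross-electrophile manifold by a redox-neutral coupling with a preformed nucleophile. It sets out from 21: bromine–lithium exchange (n-BuLi, THF, −78 °C) gives [(2S,3S)-3-(3,5-dimethoxyphenyl)-6-methoxy-2-(4-methoxyphenyl)-2,3-dihydrobenzofuran-4-yl]lithium F5, ZnCl2 converts it into chloro[(2S,3S)-3-(3,5-dimethoxyphenyl)-6-methoxy-2-(4-methoxyphenyl)-2,3-dihydrobenzofuran-4-yl]zinc F6, and this arylzinc is coupled with 10 under NiCl2·glyme and 4,4'-di-tert-butyl-2,2'-bipyridine in THF/DMF at rt (Negishi-type decarboxylative arylation). The route is rejoined at 23, and step 13 is then not needed.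

**Step 10.** Condensation may fail because the carbonyl group is shielded by bromine and the benzyloxy group on the same ring. The fallback forms the C=N bond before the crowded ketone exists. It sets out from 14: I2 and aqueous NH3 in THF convert the aldehyde into 2-bromo-4-methoxy-6-[(4-methoxyphenyl)methoxy]benzonitrile F7. Addition of 15 (THF, reflux, CuBr catalyst), quenched with MeOH, gives the N-unsubstituted ketimine 1-{2-bromo-4-methoxy-6-[(4-methoxyphenyl)methoxy]phenyl}-1-(3,5-dimethoxyphenyl)methanimine F8. Transimination with hydrazine in EtOH releases ammonia and the route is rejoined at 18; steps 8 and 9 are then not needed.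

**Step 11.** The carbene may dimerise to the azine, and enantioselectivity may erode because the ortho bromine twists the carbene-bearing ring out of conjugation; any erosion is carried into step 12, where loss of the C3' proton from the open cation would add to it. The fallback builds the trans ring by a [4+1] annulation. It sets out from 12: two equivalents of 15 give 3-bromo-2-[(3,5-dimethoxyphenyl)(hydroxy)methyl]-5-methoxyphenol F9, and sodium 4-methylbenzenesulfinate in aqueous formic acid converts it into 3-bromo-2-[(3,5-dimethoxyphenyl)(4-methylbenzenesulfonyl)methyl]-5-methoxyphenol F10. Cs2CO3 in CH2Cl2 eliminates sulfinate to the ortho-quinone methide 5-bromo-6-[(3,5-dimethoxyphenyl)methylidene]-3-methoxycyclohexa-2,4-dien-1-one F11 (not isolated). In the same flask this is intercepted by the ylide of trans-1-[(4-methoxyphenyl)methyl]-2,5-dimethylthiolan-1-ium tetrafluoroborate F12 (whichever enantiomer leads to (2S,3S)-21), a salt made from 13, trans-2,5-dimethylthiolane and AgBF4. Conjugate addition and 5-exo-tet closure of the phenoxide with loss of the thiolane give the trans ring directly, and the route is rejoined at 21; steps 8 to 12 are then not needed.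

**Step 15.** Ionisation of the benzylic C–O bonds may be followed by bromide capture or Friedel–Crafts oligomerisation instead of reclosure, cleavage of seven ethers may stay incomplete, and the free heptaphenol may be lost by oxidation on isolation. The fallback changes how the product is secured. It sets out from 23: the ethers are cleaved with the weaker Lewis acid BCl3 assisted by n-Bu4NI (CH2Cl2, −78 → 0 °C), and the crude polyphenol is acetylated at once (Ac2O, pyridine) to the heptaacetate (2S,3S)-3-(3,5-diacetoxyphenyl)-4-[(2S,3S)-5-[(E)-2-(3,5-diacetoxyphenyl)ethenyl]-2-(4-acetoxyphenyl)-2,3-dihydrobenzofuran-3-yl]-6-acetoxy-2-(4-acetoxyphenyl)-2,3-dihydrobenzofuran F13, which is stable and can be purified. Methanolysis (K2CO3, degassed MeOH, 0 °C) then rejoins the route at 24.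

## Further compounds

F1 | step 2 | methyl 2-(5-bromo-2-hydroxyphenyl)acetate | COC(=O)Cc1cc(Br)ccc1O
F2 | step 2 | methyl 2-{5-bromo-2-[(4-methoxyphenyl)methoxy]phenyl}acetate | COC(=O)Cc1cc(Br)ccc1OCc1ccc(OC)cc1
F3 | step 2 | methyl 2-{5-bromo-2-[(4-methoxyphenyl)methoxy]phenyl}-2-diazoacetate | COC(=O)C(=[N+]=[N-])c1cc(Br)ccc1OCc1ccc(OC)cc1
F4 | step 2 | methyl (2S,3R)-5-bromo-2-(4-methoxyphenyl)-2,3-dihydrobenzofuran-3-carboxylate | COc1ccc([C@H]2Oc3ccc(Br)cc3[C@H]2C(=O)OC)cc1
F5 | step 14 | [(2S,3S)-3-(3,5-dimethoxyphenyl)-6-methoxy-2-(4-methoxyphenyl)-2,3-dihydrobenzofuran-4-yl]lithium | [Li]c1cc(OC)cc2c1[C@H](c1cc(OC)cc(OC)c1)[C@@H](c1ccc(OC)cc1)O2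
F6 | step 14 | chloro[(2S,3S)-3-(3,5-dimethoxyphenyl)-6-methoxy-2-(4-methoxyphenyl)-2,3-dihydrobenzofuran-4-yl]zinc | Cl[Zn]c1cc(OC)cc2c1[C@H](c1cc(OC)cc(OC)c1)[C@@H](c1ccc(OC)cc1)O2
F7 | step 10 | 2-bromo-4-methoxy-6-[(4-methoxyphenyl)methoxy]benzonitrile | COc1ccc(COc2cc(OC)cc(Br)c2C#N)cc1
F8 | step 10 | 1-{2-bromo-4-methoxy-6-[(4-methoxyphenyl)methoxy]phenyl}-1-(3,5-dimethoxyphenyl)methanimine | COc1ccc(COc2cc(OC)cc(Br)c2C(=N)c2cc(OC)cc(OC)c2)cc1
F9 | step 11 | 3-bromo-2-[(3,5-dimethoxyphenyl)(hydroxy)methyl]-5-methoxyphenol | COc1cc(O)c(C(O)c2cc(OC)cc(OC)c2)c(Br)c1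
F10 | step 11 | 3-bromo-2-[(3,5-dimethoxyphenyl)(4-methylbenzenesulfonyl)methyl]-5-methoxyphenol | COc1cc(O)c(C(c2cc(OC)cc(OC)c2)S(=O)(=O)c2ccc(C)cc2)c(Br)c1
F11 | step 11 | 5-bromo-6-[(3,5-dimethoxyphenyl)methylidene]-3-methoxycyclohexa-2,4-dien-1-one | COC1=CC(=O)C(=Cc2cc(OC)cc(OC)c2)C(Br)=C1
F12 | step 11 | trans-1-[(4-methoxyphenyl)methyl]-2,5-dimethylthiolan-1-ium tetrafluoroborate (one enantiomer; the SMILES omits its stereocentres) | CC1CCC(C)[S+]1Cc1ccc(OC)cc1.F[B-](F)(F)F
F13 | step 15 | (2S,3S)-3-(3,5-diacetoxyphenyl)-4-[(2S,3S)-5-[(E)-2-(3,5-diacetoxyphenyl)ethenyl]-2-(4-acetoxyphenyl)-2,3-dihydrobenzofuran-3-yl]-6-acetoxy-2-(4-acetoxyphenyl)-2,3-dihydrobenzofuran | CC(=O)Oc1ccc([C@H]2Oc3ccc(/C=C/c4cc(OC(C)=O)cc(OC(C)=O)c4)cc3[C@@H]2c2cc(OC(C)=O)cc3c2[C@H](c2cc(OC(C)=O)cc(OC(C)=O)c2)[C@@H](c2ccc(OC(C)=O)cc2)O3)cc1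
A1 | alternative 1 | (2S,3S)-4-{[5-bromo-2-(4-methoxybenzyloxy)phenyl]dimethoxymethyl}-3-(3,5-dimethoxyphenyl)-2-(4-methoxyphenyl)-2,3-dihydrobenzofuran-6-ol | COc1ccc(COc2ccc(Br)cc2C(OC)(OC)c2cc(O)cc3c2[C@H](c2cc(OC)cc(OC)c2)[C@@H](c2ccc(OC)cc2)O3)cc1
A2 | alternative 2 | 5-bromo-3-[2-(3,5-dimethoxybenzoyl)-3,5-dimethoxyphenyl]benzofuran-2(3H)-one | COc1cc(OC)cc(C(=O)c2c(OC)cc(OC)cc2C2C(=O)Oc3ccc(Br)cc32)c1
A3 | alternative 2 | 5-bromo-3-(3,5-dimethoxybenzoyl)benzofuran-2(3H)-one | COc1cc(OC)cc(C(=O)C2C(=O)Oc3ccc(Br)cc32)c1
A4 | alternative 2 | 3,5-dimethoxybenzyne (1,2-didehydro-3,5-dimethoxybenzene) | COC1=CC(OC)=CC#C1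
A5 | alternative 3 | (2S,3S)-3-[(2S,3S)-3-(3,5-dimethoxyphenyl)-6-methoxy-2-(4-methoxyphenyl)-2,3-dihydrobenzofuran-4-yl]-2-(4-methoxyphenyl)-2,3-dihydrobenzofuran-5-carbaldehyde | COc1ccc([C@H]2Oc3ccc(C=O)cc3[C@@H]2c2cc(OC)cc3c2[C@H](c2cc(OC)cc(OC)c2)[C@@H](c2ccc(OC)cc2)O3)cc1
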